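## Retrosynthetic overview

1. Locants: C1 CHBr, C4 C(=CH2), C5 C-OH, C7 side-chain CH, C10 C-CH3. Ring A is C1-C5 plus C10, and ring B is C5-C10. The plan rests on the ring-fusion pair C5/C10. Both carbons are fully substituted. C1 (on C10) and the oxygen (on C5) lie on one face of ring B, and CH3 and C4 lie on the other. An O-C1(=O) bridge, that is a β-lactone fused to ring B, therefore defines both centres at once.
2. Late cuts are the triene C-C bond (Suzuki-Miyaura, E-vinyl iodide plus E-dienylboronate), C1-Br (inversion of an axial C1-OH) and C4=CH2 (Wittig on the unmasked ketone). The vinyl iodide goes back through alkyne and acetyl to the isopropenyl group.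
3. Ring A is cut at C1-C2. A C2 alkyllithium is acylated by the lactone carbonyl, which consumes the lactone and frees C5-OH.
4. Ring B and the lactone are cut together at C5-C10 and O-C1, giving keto acid 15 for an aldol-lactonisation.
5. Keto acid 15 comes from (R)-limonene, TosMIC (C1) and an alkylated dithiane (C2-C4). Limonene supplies C5-C10, the C10 methyl and the C7 centre, and its ring alkene is the C5/C10 bond that is cut and later re-made. Ring order: ring B with the β-lactone (step 10), then ring A (step 13).

Key step: step 10

Remark: β is the face of the C10 methyl group and α is the opposite face. Compounds 8, 9 and 11-17 are carried as mixtures of epimers at C10 (11-13 also at C5). These centres are drawn without descriptor because steps 8 and 10 erase them.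

## Route

Step 1
Reactants: 1 1,3-dithiane; 2 (2-bromoethoxy)(tert-butyl)dimethylsilane
Product: 4 tert-butyl[2-(1,3-dithian-2-yl)ethoxy]dimethylsilane, via 2-lithio-1,3-dithiane 3 (not isolated)
Conditions: n-BuLi, THF, -30 °C; then 2, -78 °C to rt
Reagents that add atoms: none
Why: Corey-Seebach alkylation, in which the sulfur-stabilised carbanion displaces the primary bromide by SN2 and provides C4 (dithiane carbon), C3 and C2 in one piece.

Step 2
Reactants: 5 (R)-limonene
Product: 7 (5R)-7,7-dimethoxy-5-(prop-1-en-2-yl)heptan-2-one, via (3R)-6-oxo-3-(prop-1-en-2-yl)heptanal 6 (not isolated)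
Conditions: O3 (1 equiv, dosed), CH2Cl2/MeOH, -78 °C; Me2S, to rt; then p-TsOH (cat.), MeOH, rt
Reagents that add atoms: ozone [O-][O+]=O; methanol CO
Why: Selective ozonolysis, since ozone consumes the trisubstituted ring alkene before the 1,1-disubstituted isopropenyl group and so cuts the future C5-C10 bond, after which acid in methanol acetalises only the aldehyde C5 because the methyl ketone ketal is disfavoured at equilibrium, and the C7 centre of limonene is not touched.

Step 3
Reactants: 7 keto acetal
Product: 8 (5R)-7,7-dimethoxy-2-methyl-5-(prop-1-en-2-yl)heptanenitrile (C10 epimers)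
Conditions: TosMIC, KOt-Bu, DME/EtOH, 0 °C to rt
Reagents that add atoms: tosylmethyl isocyanide Cc1ccc(cc1)S(=O)(=O)C[N+]#[C-]
Why: Van Leusen reductive cyanation, in which the TosMIC anion adds to the unhindered methyl ketone and the adduct collapses with loss of sulfinate and formate to the one-carbon-longer secondary nitrile (C1), whose new C10 centre does not matter because step 10 makes it planar.

Step 4
Reactants: 8 nitrile acetal
Product: 9 (5R)-2-methyl-7-oxo-5-(prop-1-en-2-yl)heptanenitrile
Conditions: 1 M aq. HCl, THF, rt
Reagents that add atoms: water O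
Why: Acid-catalysed acetal hydrolysis, under conditions that leave nitrile and isopropenyl group alone and cannot epimerise C7, which is β to the aldehyde.

Step 5
Reactants: 4 alkylated dithiane; 9 nitrile aldehyde
Product: 11 (5R)-7-hydroxy-2-methyl-5-(prop-1-en-2-yl)-7-{2-[2-(tert-butyldimethylsilyloxy)ethyl]-1,3-dithian-2-yl}heptanenitrile, via lithiated dithiane 10 (not isolated)
Conditions: 4, n-BuLi, THF, -20 °C; then 9, -78 °C; H2O
Reagents that add atoms: none
Why: Corey-Seebach acyl-anion addition forming C4-C5, because the aldehyde captures the carbanion at -78 °C faster than the hindered tertiary C-H of the nitrile is removed, and the unselectively formed C5 carbinol centre disappears in step 8.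

Step 6
Reactants: 11 hydroxy dithiane
Product: 12 (5R)-7-hydroxy-2-methyl-5-(prop-1-en-2-yl)-7-{2-[2-(tert-butyldimethylsilyloxy)ethyl]-1,3-dioxolan-2-yl}heptanenitrile
Conditions: PhI(OCOCF3)2, HOCH2CH2OH (excess), MeCN, 0 °C
Reagents that add atoms: ethylene glycol OCCO
Why: Oxidative dethioketalisation run in the presence of the diol, where activation at sulfur gives a C4 thionium/oxocarbenium ion that glycol traps, so the dithiane is exchanged in one operation for a dioxolane able to survive the later chlorite and ozone steps.

Step 7
Reactants: 12 hydroxy nitrile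
Product: 13 (5R)-7-hydroxy-2-methyl-5-(prop-1-en-2-yl)-7-{2-[2-(tert-butyldimethylsilyloxy)ethyl]-1,3-dioxolan-2-yl}heptanal
Conditions: i-Bu2AlH (2.5 equiv), toluene, -78 °C; then aq. potassium sodium tartrate, rt
Reagents that add atoms: water O
Why: Partial nitrile reduction, in which one equivalent of hydride is spent on C5-OH and the next stops at the N-aluminio imine, which the work-up hydrolyses to the aldehyde without harm to ketal or silyl ether.

Step 8
Reactants: 13 hydroxy aldehyde
Product: 14 (5R)-2-methyl-7-oxo-5-(prop-1-en-2-yl)-7-{2-[2-(tert-butyldimethylsilyloxy)ethyl]-1,3-dioxolan-2-yl}heptanal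
Conditions: Dess-Martin periodinane, CH2Cl2, rt
Reagents that add atoms: none
Why: Dess-Martin oxidation turns the hindered secondary C5 alcohol into the ketone under near-neutral conditions that leave aldehyde, alkene, ketal and silyl ether untouched.

Step 9
Reactants: 14 keto aldehyde
Product: 15 (5R)-7-{2-[2-(tert-butyldimethylsilyloxy)ethyl]-1,3-dioxolan-2-yl}-2-methyl-7-oxo-5-(prop-1-en-2-yl)heptanoic acid
Conditions: NaClO2, NaH2PO4, 2-methyl-2-butene, t-BuOH/H2O, rt
Reagents that add atoms: sodium chlorite [Na+].[O-]Cl=O
Why: Pinnick oxidation is specific for the aldehyde, and the excess of scavenger alkene keeps hypochlorous acid away from the isopropenyl group.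

Step 10
Reactants: 15 keto acid
Product: 18 (1R,4R,6S)-6-{2-[2-(tert-butyldimethylsilyloxy)ethyl]-1,3-dioxolan-2-yl}-1-methyl-4-(prop-1-en-2-yl)-7-oxabicyclo[4.2.0]octan-8-one, via tosyl mixed anhydride 16 (not isolated), via acylammonium enolate 17 (not isolated)
Conditions: TsCl (1.5 equiv), 4-pyrrolidinopyridine (0.3 equiv), i-Pr2NEt (4 equiv), LiCl (1 equiv), CH2Cl2 (high dilution), rt, slow addition of 15
Reagents that add atoms: none
Why: TsCl converts 15 into mixed anhydride 16, 4-pyrrolidinopyridine takes over the acyl group (directly or through the alkyl(methyl)ketene) and i-Pr2NEt removes the only acidified proton, C10-H, so both C10 epimers merge in the planar enolate 17. C10 of 17 then adds to the C5 ketone and the tertiary alkoxide attacks the acylammonium carbon C1 with release of the catalyst; the closest known reaction type is the nucleophile-catalysed aldol-lactonisation of keto acids to bicyclic β-lactones (a formal ketene-ketone [2+2]), of which this α-branched acid/α-ketal ketone pair is a sterically demanding member. Ring B closes by a 6-(enolexo)-exo-trig aldol addition and the lactone by a 4-exo-trig acyl substitution. The C5/C10 relationship is fixed by the four-membered ring, which can only be cis-fused to a cyclohexane, so O and C1 end on one face and CH3 and C4 on the other. Their sense relative to C7 is set in the chair-like transition state that keeps the C7 isopropenyl group and the large ketal arm on C5 equatorial, which places O axial, C1 equatorial and CH3 axial as in (1R,4R,6S)-18. The step needs enolisation on the acid side only and ring closure faster than intermolecular acylation: only C10-H is activated by the acylpyridinium unit, the ketal makes C4 non-enolisable and raises the electrophilicity of C5, LiCl can bridge the two oxygens, and slow addition keeps 16 dilute.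

Step 11
Reactants: 18 silyl ether β-lactone
Product: 19 primary alcohol (C2-OH) of the β-lactone
Conditions: HF·pyridine, pyridine/THF, 0 °C to rt
Reagents that add atoms: none
Why: Buffered fluoride desilylation removes the primary silyl ether without generating a basic alkoxide, so the fully substituted β-lactone and the deactivated ketal persist.

Step 12
Reactants: 19 primary alcohol
Product: 20 primary iodide (C2-I) of the β-lactone
Conditions: I2, PPh3, imidazole, CH2Cl2, 0 °C
Reagents that add atoms: iodine II
Why: Appel-type iodination activates the unhindered primary alcohol quickly as its oxyphosphonium salt, so SN2 by iodide should outrun translactonisation onto C1.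

Step 13
Reactants: 20 iodo β-lactone
Product: 22 trans-decalone (C1 ketone; C4 ethylene ketal; C5 α-OH; C7 β-isopropenyl; C10 β-CH3), via primary alkyllithium 21 (not isolated)
Conditions: t-BuLi (2.1 equiv), Et2O/pentane, -78 °C; AcOH in Et2O, -78 °C
Reagents that add atoms: none
Why: Iodine-lithium exchange followed by intramolecular nucleophilic acyl substitution (Parham-type cyclisation), since exchange at the primary iodide is faster than attack of t-BuLi on the neopentyl carbonyl, the C2 carbanion reaches C1 in a 6-exo-trig mode, the strained adduct opens by expelling the C5 alkoxide, C5 and C10 are untouched so the decalin is trans, and the cold acid quench forestalls retro-aldol scrambling.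

Step 14
Reactants: 22 hydroxy ketone
Product: 23 syn-1,3-diol (C1 α-OH axial; C5 α-OH axial)
Conditions: LiBH(s-Bu)3 (3 equiv), THF, -78 to -20 °C; H2O
Reagents that add atoms: none
Why: Bulky-hydride ketone reduction, in which the axial α trajectory is closed by the C5 alkoxide and the axial hydrogens on C3 and C9, so hydride arrives along the equatorial β trajectory (as with 4,4-dimethyl-3-keto triterpenoids) and sets the axial C1 α-alcohol, while retro-aldol is held back because it would open the decalin to a ten-membered ring.

Step 15
Reactants: 23 diol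
Product: 24 C1,C5-bis(triethylsilyl) ether
Conditions: Et3SiOTf (3 equiv), 2,6-lutidine, CH2Cl2, 0 °C to rt
Reagents that add atoms: triethylsilyl trifluoromethanesulfonate CC[Si](CC)(CC)OS(=O)(=O)C(F)(F)F
Why: Silyl triflate silylation is strong enough for the hindered secondary and tertiary hydroxyl groups, leaves a ketone-derived ketal alone, and masks both acidic protons for the amide-base and organoaluminium steps.

Step 16
Reactants: 24 bis-silyl ether
Product: 25 C7 methyl ketone (acetyl in place of isopropenyl)
Conditions: O3, CH2Cl2, -78 °C; Me2S, to rt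
Reagents that add atoms: ozone [O-][O+]=O
Why: Ozonolysis of the only alkene present gives the acetyl group, and C7 is safe because its substituent is already in the favoured equatorial position.

Step 17
Reactants: 25 methyl ketone
Product: 27 C7 terminal alkyne, via enol diethyl phosphate 26 (not isolated)
Conditions: LiN(i-Pr)2 (1.1 equiv), THF, -78 °C; ClP(O)(OEt)2, -78 °C to rt; LiN(i-Pr)2 (2.5 equiv), -78 °C to rt; H2O
Reagents that add atoms: none
Why: Methyl ketone to alkyne conversion through the kinetic enol phosphate, where deprotonation at the methyl group is followed by O-phosphorylation and base-induced elimination, without involving C7-H.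

Step 18
Reactants: 27 alkyne
Product: 29 (E)-vinyl iodide C7-C(CH3)=CH-I, via alkenyldimethylalane 28 (not isolated)
Conditions: Me3Al (3 equiv), Cp2ZrCl2 (0.25 equiv), CH2Cl2, 0 °C to rt; I2, THF, -30 °C
Reagents that add atoms: trimethylaluminium C[Al](C)C; iodine II
Why: Negishi zirconium-catalysed carboalumination adds CH3 and Al syn with methyl on the internal carbon, and iodinolysis with retention fixes the E trisubstituted alkene at a stage that holds no bromide, free hydroxyl or other alkene.

Step 19
Reactants: 29 protected vinyl iodide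
Product: 30 keto diol (C4 ketone; C1 α-OH; C5 α-OH)
Conditions: 3 M aq. HCl, THF, 45 °C
Reagents that add atoms: water O
Why: Acid hydrolysis removes both silyl ethers and the ketal in one operation, and the strong acid this deactivated ketal needs is tolerated because a cation at C5 next to the carbonyl carbon is disfavoured and the vinyl iodide is acid-stable.

Step 20
Reactants: 30 keto diol
Product: 31 exocyclic alkene diol (C4=CH2)
Conditions: Ph3PCH3Br (6 equiv), KOt-Bu (5.5 equiv), THF, 0 to 40 °C
Reagents that add atoms: methyltriphenylphosphonium bromide C[P+](c1ccccc1)(c1ccccc1)c1ccccc1.[Br-]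
Why: Wittig methylenation with excess ylide tolerates the two hydroxyl groups as alkoxides, and it is placed before bromination because a C5 alkoxide facing an equatorial C1-Br anti-periplanar to C5-C10 would invite Grob fragmentation.

Step 21
Reactants: 31 diol
Product: 32 C1 β-bromide (equatorial) with free C5-OH
Conditions: CBr4 (3 equiv), PPh3 (3 equiv), toluene, 70 °C
Reagents that add atoms: carbon tetrabromide BrC(Br)(Br)Br
Why: Appel bromination, in which only the secondary C1-OH forms the oxyphosphonium salt, bromide enters from the β face by SN2 with inversion to give the equatorial bromide, the C5 oxygen cannot interfere because it is on the same face as the leaving group, and the neutral medium produces no alkoxide.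

Step 22
Reactants: 33 2-methylbut-1-en-3-yne
Product: 34 (E)-4,4,5,5-tetramethyl-2-(3-methylbuta-1,3-dien-1-yl)-1,3,2-dioxaborolane
Conditions: pinacolborane, Cp2Zr(H)Cl (5 mol %), CH2Cl2, rt, sealed flask
Reagents that add atoms: pinacolborane B1OC(C)(C)C(C)(C)O1
Why: Zirconium-catalysed hydroboration adds H and B syn to the terminal alkyne with boron at the terminus, which gives the E-dienylboronate and spares the 1,1-disubstituted alkene.

Step 23
Reactants: 32 bromo vinyl iodide; 34 dienylboronate
Product: 35 target CNP0385268.1, (1R,5R,7R,10R) in the locants used here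
Conditions: Pd(dppf)Cl2 (5 mol %), 3 M aq. K3PO4, THF, rt, degassed, dark
Reagents that add atoms: none
Why: Suzuki-Miyaura alkenyl-alkenyl coupling proceeds with retention at both partners to the (E,E)-triene, zerovalent palladium inserts into the vinyl C-I bond far faster than into the hindered secondary C-Br bond, and aqueous phosphate is too weak a base to ionise the tertiary alcohol.

## Compound list

1 | 1,3-dithiane | C1CSCSC1 | starting material
2 | (2-bromoethoxy)(tert-butyl)dimethylsilane | BrCCO[Si](C)(C)C(C)(C)C | starting material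
3 | 2-lithio-1,3-dithiane | [Li]C1SCCCS1 | intermediate
4 | tert-butyl[2-(1,3-dithian-2-yl)ethoxy]dimethylsilane | C1CSC(CCO[Si](C)(C)C(C)(C)C)SC1 | intermediate
5 | (R)-limonene | CC1=CC[C@@H](CC1)C(=C)C | starting material
6 | (3R)-6-oxo-3-(prop-1-en-2-yl)heptanal | CC(=O)CC[C@@H](C(C)=C)CC=O | intermediate
7 | (5R)-7,7-dimethoxy-5-(prop-1-en-2-yl)heptan-2-one | CC(=O)CC[C@@H](C(C)=C)CC(OC)OC | intermediate
8 | (5R)-7,7-dimethoxy-2-methyl-5-(prop-1-en-2-yl)heptanenitrile | N#CC(C)CC[C@@H](C(C)=C)CC(OC)OC | intermediate
9 | (5R)-2-methyl-7-oxo-5-(prop-1-en-2-yl)heptanenitrile | N#CC(C)CC[C@@H](C(C)=C)CC=O | intermediate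
10 | 2-lithio derivative of 4 | [Li]C1(CCO[Si](C)(C)C(C)(C)C)SCCCS1 | intermediate
11 | C5 carbinol with C4 dithiane and C1 nitrile | N#CC(C)CC[C@@H](C(C)=C)CC(O)C1(CCO[Si](C)(C)C(C)(C)C)SCCCS1 | intermediate
12 | C5 carbinol with C4 dioxolane and C1 nitrile | N#CC(C)CC[C@@H](C(C)=C)CC(O)C1(CCO[Si](C)(C)C(C)(C)C)OCCO1 | intermediate
13 | C5 carbinol with C4 dioxolane and C1 aldehyde | O=CC(C)CC[C@@H](C(C)=C)CC(O)C1(CCO[Si](C)(C)C(C)(C)C)OCCO1 | intermediate
14 | C5 ketone with C4 dioxolane and C1 aldehyde | O=CC(C)CC[C@@H](C(C)=C)CC(=O)C1(CCO[Si](C)(C)C(C)(C)C)OCCO1 | intermediate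
15 | α-methyl keto acid (key-step precursor) | OC(=O)C(C)CC[C@@H](C(C)=C)CC(=O)C1(OCCO1)CCO[Si](C)(C)C(C)(C)C | intermediate
16 | carboxylic 4-toluenesulfonic mixed anhydride of 15 | Cc1ccc(cc1)S(=O)(=O)OC(=O)C(C)CC[C@@H](C(C)=C)CC(=O)C2(OCCO2)CCO[Si](C)(C)C(C)(C)C | intermediate
17 | 4-pyrrolidinopyridinium enolate of 15 | [O-]C(=C(C)CC[C@@H](C(C)=C)CC(=O)C1(OCCO1)CCO[Si](C)(C)C(C)(C)C)[n+]2ccc(cc2)N3CCCC3 | intermediate
18 | cyclohexane-fused β-lactone (key-step product), (1R,4R,6S) | C=C(C)[C@@H]1CC[C@@]2(C)C(=O)O[C@@]2(C3(OCCO3)CCO[Si](C)(C)C(C)(C)C)C1 | intermediate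
19 | β-lactone primary alcohol | C=C(C)[C@@H]1CC[C@@]2(C)C(=O)O[C@@]2(C3(OCCO3)CCO)C1 | intermediate
20 | β-lactone primary iodide | C=C(C)[C@@H]1CC[C@@]2(C)C(=O)O[C@@]2(C3(OCCO3)CCI)C1 | intermediate
21 | β-lactone primary alkyllithium | C=C(C)[C@@H]1CC[C@@]2(C)C(=O)O[C@@]2(C3(OCCO3)CC[Li])C1 | intermediate
22 | trans-decalone, C1 ketone, C5 α-OH, C4 ketal | C=C(C)[C@@H]1CC[C@@]2(C)C(=O)CCC3(OCCO3)[C@]2(O)C1 | intermediate
23 | C1α,C5α-diol, C4 ketal | C=C(C)[C@@H]1CC[C@@]2(C)[C@@H](O)CCC3(OCCO3)[C@]2(O)C1 | intermediate
24 | bis(triethylsilyl) ether of 23 | C=C(C)[C@@H]1CC[C@@]2(C)[C@@H](O[Si](CC)(CC)CC)CCC3(OCCO3)[C@]2(O[Si](CC)(CC)CC)C1 | intermediate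
25 | C7 methyl ketone | CC(=O)[C@@H]1CC[C@@]2(C)[C@@H](O[Si](CC)(CC)CC)CCC3(OCCO3)[C@]2(O[Si](CC)(CC)CC)C1 | intermediate
26 | C7 enol diethyl phosphate | C=C(OP(=O)(OCC)OCC)[C@@H]1CC[C@@]2(C)[C@@H](O[Si](CC)(CC)CC)CCC3(OCCO3)[C@]2(O[Si](CC)(CC)CC)C1 | intermediate
27 | C7 terminal alkyne | C#C[C@@H]1CC[C@@]2(C)[C@@H](O[Si](CC)(CC)CC)CCC3(OCCO3)[C@]2(O[Si](CC)(CC)CC)C1 | intermediate
28 | (E)-alkenyldimethylalane | C[Al](C)/C=C(\C)[C@@H]1CC[C@@]2(C)[C@@H](O[Si](CC)(CC)CC)CCC3(OCCO3)[C@]2(O[Si](CC)(CC)CC)C1 | intermediate
29 | (E)-vinyl iodide, fully protected | I/C=C(\C)[C@@H]1CC[C@@]2(C)[C@@H](O[Si](CC)(CC)CC)CCC3(OCCO3)[C@]2(O[Si](CC)(CC)CC)C1 | intermediate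
30 | (E)-vinyl iodide keto diol | I/C=C(\C)[C@@H]1CC[C@@]2(C)[C@@H](O)CCC(=O)[C@]2(O)C1 | intermediate
31 | (E)-vinyl iodide, C4 methylidene diol | I/C=C(\C)[C@@H]1CC[C@@]2(C)[C@@H](O)CCC(=C)[C@]2(O)C1 | intermediate
32 | (E)-vinyl iodide, C1 β-bromide, C5-OH | I/C=C(\C)[C@@H]1CC[C@@]2(C)[C@H](Br)CCC(=C)[C@]2(O)C1 | intermediate
33 | 2-methylbut-1-en-3-yne | C=C(C)C#C | starting material
34 | (E)-dienyl pinacol boronate | C=C(C)/C=C/B1OC(C)(C)C(C)(C)O1 | intermediate
35 | (1R,4aR,6R,8aR)-1-bromo-8a-methyl-4-methylidene-6-[(2E,4E)-6-methylhepta-2,4,6-trien-2-yl]octahydronaphthalen-4a(2H)-ol | C=C(C)/C=C/C=C(\C)[C@@H]1CC[C@@]2(C)[C@H](Br)CCC(=C)[C@]2(O)C1 | target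

## Step count and weak points

Total steps: 23. Longest linear sequence: 21 (steps 2-21 and 23).

**Step 10.** The enolate, or the ketene in equilibrium with it, may be lost to intermolecular acylation and dimerisation before it reaches the neopentyl-type C5 ketone. The two chair-like approaches may also be poorly differentiated.

The fallback activates the ketone instead of the acid. It sets out from 15.
- 1-Chloro-N,N,2-trimethylprop-1-en-1-amine in CH2Cl2 at 0 °C should give the acid chloride F1 under neutral conditions.
- Et3N in toluene should dehydrochlorinate it to the alkyl(methyl)ketene F2.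
- F2 is then exposed at high dilution to MgBr2·OEt2. This Lewis acid can chelate the C5 carbonyl oxygen and one ketal oxygen.
- A Lewis-acid-promoted ketene-carbonyl [2+2] cycloaddition follows. This reaction type is known under chelation control for α-alkoxy aldehydes.
- The cis-fusion constraint and the equatorial preferences are the same, and the sequence returns to the route at 18.

**Step 13.** t-BuLi may attack the lactone carbonyl, or the alkyllithium may be protonated, before C2 reaches C1 through the strained bridged adduct.

The fallback replaces the non-stabilised carbanion by a stabilised one that can be warmed. It sets out from 20.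
- PhSO2Na in DMF should give the phenyl sulfone F3.
- LiN(SiMe3)2 (2 equiv) in THF, -78 to 0 °C, should form the α-sulfonyl carbanion.
- This carbanion is acylated by the lactone to the β-keto sulfone F4, held as its anion so that retro-aldol is suppressed.
- Reductive desulfonylation with SmI2 in THF/MeOH at -78 °C returns to the route at 22.

**Step 21.** Three processes may outrun substitution at the neopentyl centre or accompany the heating it needs:
- elimination toward C2;
- migration of the anti-periplanar C10 methyl group;
- ionisation of the tertiary allylic C5-OH.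

The fallback swaps the order of olefination and substitution. It sets out from 30, where C5-O lies next to a carbonyl group and cannot ionise.
- Tf2O and pyridine in CH2Cl2 at -40 °C should give the C1 triflate F5.
- Bu4NBr in toluene, 0 °C to rt, should displace it with inversion to the bromo ketol F6.
- Petasis methylenation with Cp2TiMe2 in toluene at 65 °C is non-basic, so no free alkoxide faces the C1-Br bond. It installs C4=CH2 and returns to the route at 32.

## Further compounds

F1 | step 10 | acid chloride of 15 | ClC(=O)C(C)CC[C@@H](C(C)=C)CC(=O)C1(OCCO1)CCO[Si](C)(C)C(C)(C)C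
F2 | step 10 | alkyl(methyl)ketene from F1 | O=C=C(C)CC[C@@H](C(C)=C)CC(=O)C1(OCCO1)CCO[Si](C)(C)C(C)(C)C
F3 | step 13 | β-lactone C2 phenyl sulfone | C=C(C)[C@@H]1CC[C@@]2(C)C(=O)O[C@@]2(C3(OCCO3)CCS(=O)(=O)c4ccccc4)C1
F4 | step 13 | C2-phenylsulfonyl derivative of 22 (β-keto sulfone) | C=C(C)[C@@H]1CC[C@@]2(C)C(=O)C(S(=O)(=O)c4ccccc4)CC3(OCCO3)[C@]2(O)C1
F5 | step 21 | C1 α-triflate of 30 | I/C=C(\C)[C@@H]1CC[C@@]2(C)[C@@H](OS(=O)(=O)C(F)(F)F)CCC(=O)[C@]2(O)C1
F6 | step 21 | C1 β-bromo C4-keto C5-ol | I/C=C(\C)[C@@H]1CC[C@@]2(C)[C@H](Br)CCC(=O)[C@]2(O)C1
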